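## Analysis of the target

The target (22) is a 1,4-disubstituted tetralin (aromatic ring A, saturated ring B) whose sp3 carbon C4 is bonded to C1' of a naphthalene (ring C holds C1'–C4', ring D holds C5'–C8'). In the locants used here, C1 is the carbinol carbon, C4 the aryl-bearing carbon and C5 the methoxy-bearing carbon of ring A, peri to C4. The naphthalene carries a free hydroxyl at C4' and a methoxy group at C5', peri to each other. The two stereocentres, C1 and C4, are both S and cis on ring B. They are separated by the C2–C3 bridge, so neither has a neighbouring group through which the other could be relayed directly. The sensitive groups are the secondary benzylic alcohol (ionization, elimination, hydrogenolysis), the para-alkylated 1-naphthol (air oxidation, especially as its anion) and the doubly benzylic C4–H. The difficulties are the crowded diarylmethine C4 (flanked by the C5 methoxy group and C8'–H), its absolute configuration, the cis relationship across ring B, and the distinction of the two peri oxygens. The strategy rests on ring D, which carries only the C5' oxygen, on the carbon next to the fusion atom C4a'. C8'–C7'–C6'–C5' can therefore be treated as a four-carbon acid chain on C8a' of a benzene ring C, and because C1' holds the tetralin, C4a' is the only carbon onto which that chain can close.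

## Retrosynthetic reasoning

**22 back to 19 (oxygen adjustments only).** 22 is traced to benzyl ether 21, then to naphthol 20, then to diacetate 19. No skeletal bond is cut. The order follows from how the oxygens arise: the ring-forming step delivers the C5' oxygen as an acetate, so it must be freed and methylated while the C4' oxygen still carries a group that is not methyl. That group is removed last by hydrogenolysis, the one deprotection that needs neither acid nor base, both of which the C1 carbinol and the free naphthol of 22 tolerate poorly.

**19 back to 13 (cut C5'–C4a', ring D opened).** This is the one ring-D bond whose formation cannot go to a wrong position. Cutting C8a'–C8' instead would ask for an arene–carbon bond formation with no oxygen to guide it. Cutting inside ring C would break up the ring that is attached to the stereocentre C4. The cut turns the naphthalene problem into a benzene problem and delivers the new oxygen already distinguished from the old one. In the forward direction a hot acetylating, dehydrating medium must take hydroxy acid 13 through acetate 14 and mixed anhydride 15 to ketene 16, close ring D (17), rearomatize (18) and acetylate to 19. The C1 hydroxyl needs no separate protection, because the same medium acetylates it. This is preferred to carrying an ester through the strongly basic olefination one step earlier.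

**13 back to 10 and 11 (cut C8'=C7').** The three carbons C7', C6' and C5' come from phosphonium salt 11, and the aldehyde carbon of 10 becomes C8'. The olefination has to tolerate the free C1 hydroxyl. It need not control the alkene geometry, since that is equilibrated in the ring closure.

**10 back to 9 and 8 (aldehyde unmasked, C1–H bond removed).** The aldehyde is kept as a dioxolane while C1 is a ketone, so that only one carbonyl is exposed to hydride. Going back to ketone 8 places the formation of the C1 stereocentre on a conformationally defined ring. There the C4 aryl group is pseudoaxial, and a catalyst-controlled hydride delivery is expected to act in the same sense as the substrate.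

**8 back to 5 and 7 (cut C4–C1').** This bond joins the two halves, and cutting it leaves a benzylic electrophile and an arylmetal that are each one or two steps from purchasable materials. Building ring B by acylating an acyclic diarylmethine was considered and rejected, because ring A and ring C would compete for the acylation. The forward reaction must turn racemic bromide 5 into one enantiomer of 8. A nickel-catalysed enantioconvergent arylation with arylzinc 7 is chosen. Bis(oxazoline) ligands are the class with precedent for arylzinc partners and secondary benzylic electrophiles, so one of these is used and not a tridentate pybox ligand, whose precedent lies with alkylzinc partners.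

**5 back to 4; 7 back to 6, 3, 2 and 1.** In ketone 4 the carbonyl leaves C4 as the only benzylic methylene, so a radical bromination gives 5. Arylzinc 7 comes from Grignard reagent 6, made from bromide 3. Compound 3 is aldehyde 1 after benzylation of the phenol (2) and acetalization.

## Alternatives that were turned down

**Alternative 1:** Ring C is cut across C1'–C8a' and C4'–C4a'. This gives the 4-(2-furyl)tetralone ketal A2 and 3-(pinacolboryl)benzyne A3, which brings ring D and a boron atom meant to become the C5' oxygen.
- **Forward key step:** A3, generated by halogen–magnesium exchange with iPrMgCl·LiCl, would add to A2 in a [4+2] cycloaddition to give the oxygen-bridged adduct A1. Acid opening of the bridge would then aromatize ring C with the oxygen left on C4', and the C5'–B bond would be converted into the methoxy group.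
- **For it:** It is convergent. One cycloaddition addresses both peri positions. The bulky boryl group should place itself away from the substituted furan terminus. The stereodefining bond at C4 would be made to a small 2-furyl group, not to an ortho-substituted benzene, and on this point the alternative is stronger than the chosen route.
- **Against it:** The orientation of the cycloaddition is a steric preference and is not enforced. The bridge must open at C1'–O and not at C4'–O, and a 1,2-shift of the tetralinyl group must be avoided. The acid needed for the opening acts next to a ketal. The C4' oxygen is already free when boron has to be turned into a methoxy group, so the two peri oxygens again need extra operations to be told apart. The aryne source is a multistep building block.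
- **Comparison:** The chosen strategy has a single possible closure site and distinguishes the oxygens from the moment they are formed (acetate against benzyl ether). It pays for this with a harder coupling at C4.

**Alternative 2:** Ring A is taken apart completely (C4a–C8a, C5–C6, C7–C8). This leaves the open-chain 1,7-diyne A5, which carries a methoxyalkyne, a terminal alkyne and both stereocentres, and acetylene A6.
- **Forward key step:** A [2+2+2] cyclotrimerization with [Rh(cod)2]BF4 and BINAP would form rings A and B together and give A4, the bis(silyl) ether of the target.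
- **For it:** Two rings form in one step. The crowded C4/C5 region arises by cyclization and not by coupling to an ortho-substituted arene. A symmetrical alkyne raises no regiochemical question. Only one desilylation separates A4 from the target, so the endgame is shorter than the three steps needed here.
- **Against it:** Both stereocentres must be set in an open chain by two independent asymmetric operations that cannot reinforce each other. C4 would be propargylic to an acid- and base-sensitive ynol ether and benzylic to the naphthalene. A 1,7-diyne closes its tether less readily than a 1,6-diyne, so oligomerization competes. The unsymmetrical naphthalene with differentiated peri oxygens has to be made beforehand, so that problem is only moved. The chiral ligand creates no stereocentre.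
- **Comparison:** The chosen route builds the naphthalene and differentiates its oxygens in the key step. It sets the cis relationship on a ring where substrate and catalyst are expected to cooperate.

**Alternative 3:** Ring B is cut at C1–C8a and C4–C4a. This gives 3-methoxybenzyne A9 and the 2-naphthylfuran A8.
- **Forward key step:** A9, generated by fluoride-induced elimination with CsF, would add across the furan of A8 to give the oxygen-bridged dihydronaphthalene A7. Alkene hydrogenation and hydrogenolysis of the bridge C–O bond at the aryl-bearing carbon and of the benzyl ether would complete the target.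
- **For it:** It is the shortest and most convergent plan, and on step economy it is stronger than the chosen one. The bridge oxygen fixes the face of the future C1 hydroxyl without any reagent control. One reduction could remove the bridge bond and the benzyl group together.
- **Against it:** A7 is formed racemic, so a resolution or an aryne cycloaddition with absolute control, for which no reliable model exists, is required. The methoxy group must end peri to the aryl-bearing bridgehead, which is the more crowded orientation, while 3-methoxybenzyne shows little inherent preference with 2-substituted furans. The cis outcome depends on clean inversion during C–O cleavage at a tertiary, doubly benzylic carbon, where cation character makes the stereochemical course uncertain. The differentiated naphthalene must again be prepared first.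
- **Comparison:** The chosen strategy is longer. In exchange it offers catalyst control of both stereocentres, a ring closure with one possible site, and peri oxygens that are distinguished as they are formed.

Key step: step 8

Assumption: the antipode of the bis(oxazoline) ligand in step 4 is the one that gives the S configuration at C4; which antipode this is must be established on this substrate.

## Route

Step 1
Reactants: 1 2-bromo-5-hydroxybenzaldehyde
Product: 2 5-(benzyloxy)-2-bromobenzaldehyde
Conditions: BnBr, K2CO3, DMF, rt
Reagents that add atoms: benzyl bromide, BrCc1ccccc1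
Why: Williamson ether synthesis on the phenoxide; the benzyl ether protects the future C4' oxygen through organometallic, hydride, basic and hot acetylating conditions and is removable at the end without acid or base.

Step 2
Reactants: 2 5-(benzyloxy)-2-bromobenzaldehyde
Product: 3 2-[5-(benzyloxy)-2-bromophenyl]-1,3-dioxolane
Conditions: HOCH2CH2OH, p-TsOH·H2O (cat.), toluene, reflux, Dean–Stark
Reagents that add atoms: ethylene glycol, OCCO
Why: Acid-catalysed acetalization driven by azeotropic removal of water; the dioxolane masks the future C8' aldehyde against the Grignard reagent and borane.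

Step 3
Reactants: 4 5-methoxy-3,4-dihydronaphthalen-1(2H)-one (5-methoxy-1-tetralone)
Product: 5 rac-4-bromo-5-methoxy-3,4-dihydronaphthalen-1(2H)-one
Conditions: NBS, AIBN (cat.), PhCF3, 80 °C
Reagents that add atoms: N-bromosuccinimide, O=C1CCC(=O)N1Br
Why: Wohl–Ziegler radical bromination; C4 is the only benzylic methylene, and non-polar radical conditions disfavour ring and alpha bromination. The racemate is acceptable because step 4 erases the configuration; 5 is used promptly because loss of HBr would aromatize it.

Step 4
Reactants: 3 2-[5-(benzyloxy)-2-bromophenyl]-1,3-dioxolane; 5 rac-4-bromo-5-methoxy-3,4-dihydronaphthalen-1(2H)-one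
Product: 8 (S)-4-[4-(benzyloxy)-2-(1,3-dioxolan-2-yl)phenyl]-5-methoxy-3,4-dihydronaphthalen-1(2H)-one, via arylmagnesium bromide 6 (not isolated), via arylzinc iodide 7 (not isolated)
Conditions: 3, Mg, LiCl, THF, rt; ZnI2, THF, 0 °C; then 5, NiBr2·diglyme (10 mol %), chiral bis(oxazoline) ligand (13 mol %), CH2Cl2/THF, −45 °C
Reagents that add atoms: none
Why: Enantioconvergent nickel-catalysed Negishi arylation of a racemic secondary benzylic halide: halogen abstraction gives a planar C4 radical that has lost the configuration of 5, and the chiral nickel–aryl complex captures it and reductively eliminates on one face, so the ligand sets C4. Ketone, acetal and benzyl ether are inert to the arylzinc reagent at this temperature.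

Step 5
Reactants: 8 (S)-4-[4-(benzyloxy)-2-(1,3-dioxolan-2-yl)phenyl]-5-methoxy-3,4-dihydronaphthalen-1(2H)-one
Product: 9 (1S,4S)-4-[4-(benzyloxy)-2-(1,3-dioxolan-2-yl)phenyl]-5-methoxy-1,2,3,4-tetrahydronaphthalen-1-ol
Conditions: (R)-2-methyl-CBS-oxazaborolidine (15 mol %), BH3·SMe2, THF, −20 °C; MeOH
Reagents that add atoms: none
Why: Corey–Bakshi–Shibata reduction; with ring A as the large group the (R)-catalyst delivers hydride to the face that gives the 1S carbinol. The C5 methoxy group forces the C4 aryl group pseudoaxial, and that same face is anti to it, so catalyst and substrate should reinforce each other and give the cis alcohol.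

Step 6
Reactants: 9 (1S,4S)-4-[4-(benzyloxy)-2-(1,3-dioxolan-2-yl)phenyl]-5-methoxy-1,2,3,4-tetrahydronaphthalen-1-ol
Product: 10 5-(benzyloxy)-2-[(1S,4S)-4-hydroxy-8-methoxy-1,2,3,4-tetrahydronaphthalen-1-yl]benzaldehyde
Conditions: 1 M aq. HCl, THF, rt
Reagents that add atoms: water, O
Why: Acetal hydrolysis with dilute acid at room temperature; the C1 carbinol is not activated by the methoxy group (meta to C8a) and should not ionize under these conditions.

Step 7
Reactants: 10 5-(benzyloxy)-2-[(1S,4S)-4-hydroxy-8-methoxy-1,2,3,4-tetrahydronaphthalen-1-yl]benzaldehyde; 11 (2-carboxyethyl)triphenylphosphonium bromide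
Product: 13 (E)-4-{5-(benzyloxy)-2-[(1S,4S)-4-hydroxy-8-methoxy-1,2,3,4-tetrahydronaphthalen-1-yl]phenyl}but-3-enoic acid, via carboxylate ylide 12 (not isolated)
Conditions: 11 (2.5 equiv), NaN(SiMe3)2 (5 equiv), THF, −78 to 0 °C; then 10, 0 °C to rt; aq. HCl work-up
Reagents that add atoms: none
Why: Wittig olefination with the carboxylate-bearing ylide, which normally gives E-configured 4-arylbut-3-enoic acids; the geometry is not critical because it equilibrates in step 8. The free hydroxyl is tolerated, as the ylide is too weak a base to be consumed by it.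

Step 8
Reactants: 13 (E)-4-{5-(benzyloxy)-2-[(1S,4S)-4-hydroxy-8-methoxy-1,2,3,4-tetrahydronaphthalen-1-yl]phenyl}but-3-enoic acid
Product: 19 (1S,4S)-4-[5-acetoxy-4-(benzyloxy)naphthalen-1-yl]-5-methoxy-1,2,3,4-tetrahydronaphthalen-1-yl acetate, via acetoxy acid 14 (not isolated), via mixed anhydride 15 (not isolated), via dienylketene 16 (not isolated), via ring-fused dienone 17 (not isolated), via naphthol 18 (not isolated)
Conditions: Ac2O, NaOAc, 60 °C then reflux (ca. 140 °C), argon
Reagents that add atoms: acetic anhydride, CC(=O)OC(C)=O
Why: Acetic anhydride acetylates the C1 hydroxyl (14) and converts the acid into mixed anhydride 15; acetate removes a C6' proton, loss of acetate gives the vinylketene, and reversible dienolate formation at this temperature equilibrates the C8'=C7' geometry so that the (Z)-dienylketene 16 is available. The ketene C=C, the C8'=C7' bond and the C8a'=C4a' bond of ring C form a hexatriene that undergoes a thermally allowed disrotatory six-electron electrocyclization, forming C5'–C4a' and closing the six-membered ring D as dienone 17. Tautomerization of 17 restores the aromaticity of ring C to give naphthol 18, which is acetylated to 19. The closest known reaction type is the conversion of 4-arylbut-3-enoic acids and of Stobbe half-esters into 1-naphthyl acetates in hot acetic anhydride with sodium acetate. No stereocentre is created, since the sp3 carbon of 17 is lost on aromatization; C1 and C4 are spectators, C1 being held as an acetate that is not expected to ionize in the acetate-buffered medium. The selectivity needed is the site of ring closure, and the substrate secures it: C1' is occupied by the tetralin, so C4a' is the only ortho carbon that can rearomatize after bond formation, and the bulky ortho substituent also turns the chain toward C4a'. The new oxygen therefore appears at C5', peri to the benzyloxy group and already distinguished from it as an acetate.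

Step 9
Reactants: 19 (1S,4S)-4-[5-acetoxy-4-(benzyloxy)naphthalen-1-yl]-5-methoxy-1,2,3,4-tetrahydronaphthalen-1-yl acetate
Product: 20 (1S,4S)-4-[4-(benzyloxy)-5-hydroxynaphthalen-1-yl]-5-methoxy-1,2,3,4-tetrahydronaphthalen-1-ol
Conditions: K2CO3, MeOH/THF, rt, argon
Reagents that add atoms: none
Why: Base-catalysed transesterification cleaves the aryl acetate quickly and the secondary acetate more slowly; acyl–oxygen cleavage leaves C1 untouched, and exclusion of air protects the naphtholate.

Step 10
Reactants: 20 (1S,4S)-4-[4-(benzyloxy)-5-hydroxynaphthalen-1-yl]-5-methoxy-1,2,3,4-tetrahydronaphthalen-1-ol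
Product: 21 (1S,4S)-4-[4-(benzyloxy)-5-methoxynaphthalen-1-yl]-5-methoxy-1,2,3,4-tetrahydronaphthalen-1-ol
Conditions: MeI, K2CO3, DMF, rt, argon
Reagents that add atoms: iodomethane, CI
Why: Williamson O-methylation; carbonate deprotonates only the naphthol, so the C1 alcohol is not alkylated.

Step 11
Reactants: 21 (1S,4S)-4-[4-(benzyloxy)-5-methoxynaphthalen-1-yl]-5-methoxy-1,2,3,4-tetrahydronaphthalen-1-ol
Product: 22 (1S,4S)-4-(4-hydroxy-5-methoxynaphthalen-1-yl)-5-methoxy-1,2,3,4-tetrahydronaphthalen-1-ol
Conditions: H2 (1 atm), 10% Pd/C, EtOAc, rt
Reagents that add atoms: none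
Why: Hydrogenolysis of the aryl benzyl ether under neutral conditions; aryl benzyl ethers are cleaved much faster than a secondary benzylic alcohol is reduced in a non-acidic solvent, and the reaction is stopped at full conversion of 21.

## Compound list

1 | 2-bromo-5-hydroxybenzaldehyde | O=Cc1cc(O)ccc1Br | starting material
2 | 5-(benzyloxy)-2-bromobenzaldehyde | O=Cc1cc(OCc2ccccc2)ccc1Br | intermediate
3 | 2-[5-(benzyloxy)-2-bromophenyl]-1,3-dioxolane | Brc1ccc(OCc2ccccc2)cc1C1OCCO1 | intermediate
4 | 5-methoxy-3,4-dihydronaphthalen-1(2H)-one (5-methoxy-1-tetralone) | COc1cccc2c1CCCC2=O | starting material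
5 | rac-4-bromo-5-methoxy-3,4-dihydronaphthalen-1(2H)-one | COc1cccc2c1C(Br)CCC2=O | intermediate
6 | [4-(benzyloxy)-2-(1,3-dioxolan-2-yl)phenyl]magnesium bromide (not isolated) | Br[Mg]c1ccc(OCc2ccccc2)cc1C1OCCO1 | intermediate
7 | [4-(benzyloxy)-2-(1,3-dioxolan-2-yl)phenyl]zinc iodide (not isolated) | I[Zn]c1ccc(OCc2ccccc2)cc1C1OCCO1 | intermediate
8 | (S)-4-[4-(benzyloxy)-2-(1,3-dioxolan-2-yl)phenyl]-5-methoxy-3,4-dihydronaphthalen-1(2H)-one | COc1cccc2c1[C@H](c1ccc(OCc3ccccc3)cc1C1OCCO1)CCC2=O | intermediate
9 | (1S,4S)-4-[4-(benzyloxy)-2-(1,3-dioxolan-2-yl)phenyl]-5-methoxy-1,2,3,4-tetrahydronaphthalen-1-ol | COc1cccc2c1[C@H](c1ccc(OCc3ccccc3)cc1C1OCCO1)CC[C@@H]2O | intermediate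
10 | 5-(benzyloxy)-2-[(1S,4S)-4-hydroxy-8-methoxy-1,2,3,4-tetrahydronaphthalen-1-yl]benzaldehyde | COc1cccc2c1[C@H](c1ccc(OCc3ccccc3)cc1C=O)CC[C@@H]2O | intermediate
11 | (2-carboxyethyl)triphenylphosphonium bromide | OC(=O)CC[P+](c1ccccc1)(c1ccccc1)c1ccccc1.[Br-] | starting material
12 | sodium 3-(triphenylphosphoranylidene)propanoate (carboxylate ylide, not isolated) | [Na+].[O-]C(=O)CC=P(c1ccccc1)(c1ccccc1)c1ccccc1 | intermediate
13 | (E)-4-{5-(benzyloxy)-2-[(1S,4S)-4-hydroxy-8-methoxy-1,2,3,4-tetrahydronaphthalen-1-yl]phenyl}but-3-enoic acid | COc1cccc2c1[C@H](c1ccc(OCc3ccccc3)cc1/C=C/CC(=O)O)CC[C@@H]2O | intermediate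
14 | (E)-4-{2-[(1S,4S)-4-acetoxy-8-methoxy-1,2,3,4-tetrahydronaphthalen-1-yl]-5-(benzyloxy)phenyl}but-3-enoic acid (not isolated) | COc1cccc2c1[C@H](c1ccc(OCc3ccccc3)cc1/C=C/CC(=O)O)CC[C@@H]2OC(C)=O | intermediate
15 | acetic (E)-4-{2-[(1S,4S)-4-acetoxy-8-methoxy-1,2,3,4-tetrahydronaphthalen-1-yl]-5-(benzyloxy)phenyl}but-3-enoic anhydride (not isolated) | COc1cccc2c1[C@H](c1ccc(OCc3ccccc3)cc1/C=C/CC(=O)OC(C)=O)CC[C@@H]2OC(C)=O | intermediate
16 | (Z)-4-{2-[(1S,4S)-4-acetoxy-8-methoxy-1,2,3,4-tetrahydronaphthalen-1-yl]-5-(benzyloxy)phenyl}buta-1,3-dien-1-one (dienylketene, not isolated) | COc1cccc2c1[C@H](c1ccc(OCc3ccccc3)cc1/C=C\C=C=O)CC[C@@H]2OC(C)=O | intermediate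
17 | (1S,4S)-4-[4-(benzyloxy)-5-oxo-4a,5-dihydronaphthalen-1-yl]-5-methoxy-1,2,3,4-tetrahydronaphthalen-1-yl acetate (either C4a' epimer, not isolated) | COc1cccc2c1[C@H](C1=CC=C(OCc3ccccc3)C3C(=O)C=CC=C13)CC[C@@H]2OC(C)=O | intermediate
18 | (1S,4S)-4-[4-(benzyloxy)-5-hydroxynaphthalen-1-yl]-5-methoxy-1,2,3,4-tetrahydronaphthalen-1-yl acetate (not isolated) | COc1cccc2c1[C@H](c1ccc(OCc3ccccc3)c3c(O)cccc13)CC[C@@H]2OC(C)=O | intermediate
19 | (1S,4S)-4-[5-acetoxy-4-(benzyloxy)naphthalen-1-yl]-5-methoxy-1,2,3,4-tetrahydronaphthalen-1-yl acetate | COc1cccc2c1[C@H](c1ccc(OCc3ccccc3)c3c(OC(C)=O)cccc13)CC[C@@H]2OC(C)=O | intermediate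
20 | (1S,4S)-4-[4-(benzyloxy)-5-hydroxynaphthalen-1-yl]-5-methoxy-1,2,3,4-tetrahydronaphthalen-1-ol | COc1cccc2c1[C@H](c1ccc(OCc3ccccc3)c3c(O)cccc13)CC[C@@H]2O | intermediate
21 | (1S,4S)-4-[4-(benzyloxy)-5-methoxynaphthalen-1-yl]-5-methoxy-1,2,3,4-tetrahydronaphthalen-1-ol | COc1cccc2c1[C@H](c1ccc(OCc3ccccc3)c3c(OC)cccc13)CC[C@@H]2O | intermediate
22 | (1S,4S)-4-(4-hydroxy-5-methoxynaphthalen-1-yl)-5-methoxy-1,2,3,4-tetrahydronaphthalen-1-ol | COc1cccc2c1[C@H](c1ccc(O)c3c(OC)cccc13)CC[C@@H]2O | target

## Step count and least certain steps

Total step count: 11. Longest linear sequence: 10 steps (from 1 through steps 1, 2 and 4 to 11); step 3 is a one-step branch from 4.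

**Step 8 (key step).** The closure has to take place at a carbon flanked by the benzyloxy group and the side chain, and it needs prior E-to-Z equilibration. If closure is slow, the ketene can oligomerize, and prolonged heating could start to ionize or eliminate the C1 acetate. The fallback replaces the pericyclic closure by an ionic one on the saturated chain, and sets out from 13.
- 13 is acetylated (Ac2O, pyridine, DMAP; aqueous NaHCO3 work-up) and 14 is isolated.
- Diimide reduction of the C8'=C7' bond (2-nitrobenzenesulfonylhydrazide, Et3N) gives 4-{2-[(1S,4S)-4-acetoxy-8-methoxy-1,2,3,4-tetrahydronaphthalen-1-yl]-5-(benzyloxy)phenyl}butanoic acid F1.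
- Oxalyl chloride with catalytic DMF gives the acid chloride F2.
- Intramolecular Friedel–Crafts acylation (SnCl4, CH2Cl2, −78 to −20 °C), again possible only at C4a', gives the ring D ketone F3.
- Alpha-bromination at C6' (PhNMe3Br3, THF, 0 °C) gives the bromo ketone F4, and dehydrobromination (LiBr, Li2CO3, DMF, 120 °C) with tautomerization gives naphthol 18.
- Methanolysis of the C1 acetate of 18 (K2CO3, MeOH) rejoins the route at 20.

**Step 4.** Both partners are ortho-substituted (the C5 methoxy group next to the radical centre, the acetal next to zinc), so the enantioselectivity may be poor and the coupling slow. Loss of HBr from 5, or beta-hydride elimination at nickel, would aromatize the tetralone. The fallback gives up asymmetric catalysis for a resolution, and sets out from 3 and 5.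
- Arylzinc 7 is coupled with 5 using the achiral catalyst NiCl2·glyme/4,4'-di-tert-butyl-2,2'-bipyridine to give the racemic ketone F5.
- NaBH4 (MeOH/THF, −20 °C) should attack anti to the pseudoaxial aryl group and give the racemic cis alcohol F6.
- Acylation with (1S)-camphanic chloride (pyridine, DMAP) gives the (1S,4S) camphanate F7 and the (1R,4R) camphanate F8, which are separated by chromatography or crystallization.
- Hydrolysis of F7 (LiOH, THF/H2O) rejoins the route at 9.

**Step 5.** Facial selectivity may be incomplete if the catalyst and the ring conformation do not cooperate as expected, or if uncatalysed borane reduction competes. The fallback converts the wrong epimer and sets out from 8.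
- The C1 epimer formed in the reduction, (1R,4S)-4-[4-(benzyloxy)-2-(1,3-dioxolan-2-yl)phenyl]-5-methoxy-1,2,3,4-tetrahydronaphthalen-1-ol F9, is separated by chromatography.
- Mitsunobu reaction (4-nitrobenzoic acid, PPh3, DIAD, THF) inverts it to the (1S,4S) 4-nitrobenzoate F10.
- Methanolysis (K2CO3, MeOH) rejoins the route at 9, so that both epimers converge.

**Step 7.** The aldehyde sits ortho to the bulky tetralinyl group and may react slowly, while the ylide decays by loss of PPh3 to acrylate. The fallback builds the chain in two stages and sets out from 10.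
- Wittig reaction with the methoxymethylene ylide ((methoxymethyl)triphenylphosphonium chloride, KN(SiMe3)2, THF), which is small and reactive, gives the enol ether F11.
- Hydrolysis (aq. HCl, THF) gives the arylacetaldehyde F12.
- Doebner–Knoevenagel condensation with malonic acid (Et3N, 90 °C) with decarboxylation gives the aryl-conjugated beta,gamma-unsaturated acid and rejoins the route at 13.

**Step 11.** Over-reduction is the risk: hydrogenolysis of the C1–O bond or partial saturation of the electron-rich naphthalene, followed by air oxidation of the product on work-up. The fallback protects the carbinol and sets out from 21.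
- Silylation (TBSCl, imidazole, DMF) gives the C1 tert-butyldimethylsilyl ether F13; the bulky silyl group is expected to resist hydrogenolysis.
- Hydrogenolysis (H2, Pd/C, EtOAc) gives the naphthol silyl ether F14.
- Bu4NF in THF rejoins the route at 22.

## Further compounds

F1 | step 8 | 4-{2-[(1S,4S)-4-acetoxy-8-methoxy-1,2,3,4-tetrahydronaphthalen-1-yl]-5-(benzyloxy)phenyl}butanoic acid | COc1cccc2c1[C@H](c1ccc(OCc3ccccc3)cc1CCCC(=O)O)CC[C@@H]2OC(C)=O
F2 | step 8 | 4-{2-[(1S,4S)-4-acetoxy-8-methoxy-1,2,3,4-tetrahydronaphthalen-1-yl]-5-(benzyloxy)phenyl}butanoyl chloride | COc1cccc2c1[C@H](c1ccc(OCc3ccccc3)cc1CCCC(=O)Cl)CC[C@@H]2OC(C)=O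
F3 | step 8 | (1S,4S)-4-[4-(benzyloxy)-5-oxo-5,6,7,8-tetrahydronaphthalen-1-yl]-5-methoxy-1,2,3,4-tetrahydronaphthalen-1-yl acetate | COc1cccc2c1[C@H](c1ccc(OCc3ccccc3)c3c1CCCC3=O)CC[C@@H]2OC(C)=O
F4 | step 8 | (1S,4S)-4-[4-(benzyloxy)-6-bromo-5-oxo-5,6,7,8-tetrahydronaphthalen-1-yl]-5-methoxy-1,2,3,4-tetrahydronaphthalen-1-yl acetate (C6' epimers) | COc1cccc2c1[C@H](c1ccc(OCc3ccccc3)c3c1CCC(Br)C3=O)CC[C@@H]2OC(C)=O
F5 | step 4 | rac-4-[4-(benzyloxy)-2-(1,3-dioxolan-2-yl)phenyl]-5-methoxy-3,4-dihydronaphthalen-1(2H)-one | COc1cccc2c1C(c1ccc(OCc3ccccc3)cc1C1OCCO1)CCC2=O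
F6 | step 4 | rac-cis-4-[4-(benzyloxy)-2-(1,3-dioxolan-2-yl)phenyl]-5-methoxy-1,2,3,4-tetrahydronaphthalen-1-ol (racemate, one enantiomer drawn) | COc1cccc2c1[C@H](c1ccc(OCc3ccccc3)cc1C1OCCO1)CC[C@@H]2O
F7 | step 4 | (1S,4S)-4-[4-(benzyloxy)-2-(1,3-dioxolan-2-yl)phenyl]-5-methoxy-1,2,3,4-tetrahydronaphthalen-1-yl (1S,4R)-camphanate | COc1cccc2c1[C@H](c1ccc(OCc3ccccc3)cc1C1OCCO1)CC[C@@H]2OC(=O)[C@@]12CC[C@@](C)(C(=O)O1)C2(C)C
F8 | step 4 | (1R,4R)-4-[4-(benzyloxy)-2-(1,3-dioxolan-2-yl)phenyl]-5-methoxy-1,2,3,4-tetrahydronaphthalen-1-yl (1S,4R)-camphanate | COc1cccc2c1[C@@H](c1ccc(OCc3ccccc3)cc1C1OCCO1)CC[C@H]2OC(=O)[C@@]12CC[C@@](C)(C(=O)O1)C2(C)C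
F9 | step 5 | (1R,4S)-4-[4-(benzyloxy)-2-(1,3-dioxolan-2-yl)phenyl]-5-methoxy-1,2,3,4-tetrahydronaphthalen-1-ol | COc1cccc2c1[C@H](c1ccc(OCc3ccccc3)cc1C1OCCO1)CC[C@H]2O
F10 | step 5 | (1S,4S)-4-[4-(benzyloxy)-2-(1,3-dioxolan-2-yl)phenyl]-5-methoxy-1,2,3,4-tetrahydronaphthalen-1-yl 4-nitrobenzoate | COc1cccc2c1[C@H](c1ccc(OCc3ccccc3)cc1C1OCCO1)CC[C@@H]2OC(=O)c1ccc(cc1)[N+](=O)[O-]
F11 | step 7 | (1S,4S)-4-[4-(benzyloxy)-2-(2-methoxyvinyl)phenyl]-5-methoxy-1,2,3,4-tetrahydronaphthalen-1-ol (E/Z mixture) | COc1cccc2c1[C@H](c1ccc(OCc3ccccc3)cc1C=COC)CC[C@@H]2O
F12 | step 7 | 2-{5-(benzyloxy)-2-[(1S,4S)-4-hydroxy-8-methoxy-1,2,3,4-tetrahydronaphthalen-1-yl]phenyl}acetaldehyde | COc1cccc2c1[C@H](c1ccc(OCc3ccccc3)cc1CC=O)CC[C@@H]2O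
F13 | step 11 | {[(1S,4S)-4-[4-(benzyloxy)-5-methoxynaphthalen-1-yl]-5-methoxy-1,2,3,4-tetrahydronaphthalen-1-yl]oxy}(tert-butyl)dimethylsilane | COc1cccc2c1[C@H](c1ccc(OCc3ccccc3)c3c(OC)cccc13)CC[C@@H]2O[Si](C)(C)C(C)(C)C
F14 | step 11 | 4-[(1S,4S)-4-(tert-butyldimethylsilyloxy)-8-methoxy-1,2,3,4-tetrahydronaphthalen-1-yl]-8-methoxynaphthalen-1-ol | COc1cccc2c1[C@H](c1ccc(O)c3c(OC)cccc13)CC[C@@H]2O[Si](C)(C)C(C)(C)C
A1 | alternative 1 | 1,4-epoxy-1,4-dihydronaphthalene with the ketal-protected 8-methoxy-4-oxotetralin-1-yl group at bridgehead C1' and a pinacolboryl group at C5' (one bridge diastereomer) | COc1cccc2c1[C@H]([C@@]13C=C[C@@H](O1)c1c(B4OC(C)(C)C(C)(C)O4)cccc13)CCC21OCCO1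
A2 | alternative 1 | 4-(furan-2-yl)-5-methoxy-1-tetralone ethylene ketal, C4 arranged as in the target | COc1cccc2c1[C@H](c1ccco1)CCC21OCCO1
A3 | alternative 1 | 3-(pinacolboryl)benzyne | CC1(C)OB(OC1(C)C)C1=CC=CC#C1
A4 | alternative 2 | bis(tert-butyldimethylsilyl) ether of the target | COc1cccc2c1[C@H](c1ccc(O[Si](C)(C)C(C)(C)C)c3c(OC)cccc13)CC[C@@H]2O[Si](C)(C)C(C)(C)C
A5 | alternative 2 | (3S,6S)-6-(tert-butyldimethylsilyloxy)-3-[4-(tert-butyldimethylsilyloxy)-5-methoxynaphthalen-1-yl]-1-methoxyocta-1,7-diyne | COC#C[C@H](c1ccc(O[Si](C)(C)C(C)(C)C)c2c(OC)cccc12)CC[C@H](O[Si](C)(C)C(C)(C)C)C#C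
A6 | alternative 2 | acetylene | C#C
A7 | alternative 3 | 1-[4-(benzyloxy)-5-methoxynaphthalen-1-yl]-8-methoxy-1,4-dihydro-1,4-epoxynaphthalene (the enantiomer that leads to the target) | COc1cccc2c1[C@@]3(c1ccc(OCc4ccccc4)c5c(OC)cccc15)C=C[C@@H]2O3
A8 | alternative 3 | 2-[4-(benzyloxy)-5-methoxynaphthalen-1-yl]furan | COc1cccc2c(-c3ccco3)ccc(OCc3ccccc3)c12
A9 | alternative 3 | 3-methoxybenzyne | COC1=CC=CC#C1
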